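**Retrosynthetic overview** (ring numbering as in the name of the target: C1 carries CO2Me, C4 is the stereocentre)
1. The only ring is closed last at C1=C2 by an intramolecular Still–Gennari olefination, which also sets the (1Z)-enoate.
2. The C4 stereocentre and the C4–alkenyl bond come from an enantioselective, BINOL-catalysed conjugate alkenylboration of an acyclic enal (C2–C4) with a sulcatone-derived 1,1-disubstituted alkenyl trifluoroborate.
3. The enal comes from the terminal isopropylidene of a homofarnesyl chain (site-selective dihydroxylation/cleavage, then Wittig); C1 comes from alkylation of the Still–Gennari phosphonoacetate.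
4. The (11E) alkene and C13–C14 come from Negishi carboalumination/oxirane opening of an enyne made from nerylacetone, which supplies the (7Z) alkene.

Assumption: nerylacetone is bought as the single (5Z) isomer, and the sense of induction of the new alkenylboration is taken from the closed transition-state model for enones (here S catalyst, Re face of the enal); if the first run shows the opposite sense, the R catalyst is used and nothing else changes.

**Step 1**
Reactants: 1 nerylacetone, (5Z)-6,10-dimethylundeca-5,9-dien-2-one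
Product: 3 (5Z)-6,10-dimethylundeca-5,9-dien-1-yne, via enol phosphate 2 (not isolated)
Conditions: LiN(iPr)2 (1.05 equiv), THF, −78 °C; ClP(O)(OEt)2, −78 °C → rt; then LiN(iPr)2 (2.3 equiv), THF, −78 °C → rt; aq. NH4Cl
Reagents that add atoms: none
Why: Negishi methyl ketone-to-alkyne protocol, in which the kinetic enolate is O-phosphorylated and the enol phosphate undergoes E2 elimination, leaving both trisubstituted alkenes and the Z geometry untouched.

**Step 2**
Reactants: 3 (5Z)-6,10-dimethylundeca-5,9-dien-1-yne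
Product: 6 (3E,7Z)-4,8,12-trimethyltrideca-3,7,11-trien-1-ol, via alkenylalane 4 (not isolated), via lithium alkenylaluminate 5 (not isolated)
Conditions: AlMe3 (2 equiv), Cp2ZrCl2 (0.25 equiv), CH2Cl2, 0 °C → rt; then n-BuLi, THF, −78 °C; oxirane, −78 °C → rt; aq. HCl
Reagents that add atoms: trimethylaluminium, C[Al](C)C; oxirane, C1CO1
Why: Negishi zirconium-catalysed carboalumination adds Me and Al syn across the terminal alkyne (sets the E alkene), and the derived aluminate opens oxirane with retention of the alkene geometry.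

**Step 3**
Reactants: 6 (3E,7Z)-4,8,12-trimethyltrideca-3,7,11-trien-1-ol
Product: 7 (3E,7Z)-1-iodo-4,8,12-trimethyltrideca-3,7,11-triene
Conditions: I2, PPh3, imidazole, CH2Cl2, 0 °C
Reagents that add atoms: iodine, II
Why: Appel-type (Garegg–Samuelsson) iodination of a primary alcohol proceeds by SN2 displacement of the oxyphosphonium group without touching the alkenes.

**Step 4**
Reactants: 7 (3E,7Z)-1-iodo-4,8,12-trimethyltrideca-3,7,11-triene; 8 methyl 2-[bis(2,2,2-trifluoroethoxy)phosphoryl]acetate (2 equiv)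
Product: 9 methyl (5E,9Z)-2-[bis(2,2,2-trifluoroethoxy)phosphoryl]-6,10,14-trimethylpentadeca-5,9,13-trienoate
Conditions: NaH, DMF, 0 °C; then 7, rt → 40 °C
Reagents that add atoms: none
Why: SN2 C-alkylation of the soft sodium phosphonoacetate by the primary iodide (excess 8 suppresses dialkylation); C-2 becomes a labile, racemic centre that is destroyed in step 10.

**Step 5**
Reactants: 9 methyl (5E,9Z)-2-[bis(2,2,2-trifluoroethoxy)phosphoryl]-6,10,14-trimethylpentadeca-5,9,13-trienoate
Product: 11 methyl (5E,9Z)-2-[bis(2,2,2-trifluoroethoxy)phosphoryl]-6,10-dimethyl-13-oxotrideca-5,9-dienoate, via terminal diol 10 (not isolated)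
Conditions: OsO4 (1 mol%), (DHQD)2PHAL (5 mol%), N-methylmorpholine N-oxide (1.1 equiv), acetone/H2O, 0 °C, slow addition of 9, stop at about 70% conversion; Na2SO3; then NaIO4, THF/pH 7 buffer, 0 °C
Reagents that add atoms: N-methylmorpholine N-oxide, C[N+]1([O-])CCOCC1; water, O
Why: Sharpless-type ligand-accelerated osmylation is fastest at the least hindered terminal isopropylidene under neutral conditions, and Malaprade periodate cleavage gives the aldehyde and acetone (the carbinol centre of 10 is erased).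

**Step 6**
Reactants: 11 methyl (5E,9Z)-2-[bis(2,2,2-trifluoroethoxy)phosphoryl]-6,10-dimethyl-13-oxotrideca-5,9-dienoate
Product: 12 methyl (5E,9Z,13E)-2-[bis(2,2,2-trifluoroethoxy)phosphoryl]-6,10-dimethyl-15-oxopentadeca-5,9,13-trienoate
Conditions: Ph3P=CHCHO (1.2 equiv), toluene, 80 °C
Reagents that add atoms: (triphenylphosphoranylidene)acetaldehyde, O=CC=P(c1ccccc1)(c1ccccc1)c1ccccc1
Why: Wittig reaction with the stabilised formyl ylide gives the (E)-enal and is too weakly basic to deprotonate the phosphonoacetate.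

**Step 7**
Reactants: 13 sulcatone, 6-methylhept-5-en-2-one
Product: 14 N′-[(2E)-6-methylhept-5-en-2-ylidene]-2,4,6-tri(propan-2-yl)benzenesulfonohydrazide
Conditions: 2,4,6-triisopropylbenzenesulfonohydrazide, MeOH, cat. HCl, rt
Reagents that add atoms: 2,4,6-triisopropylbenzenesulfonohydrazide, NNS(=O)(=O)c1c(C(C)C)cc(C(C)C)cc1C(C)C
Why: Acid-catalysed hydrazone condensation gives the trisylhydrazone needed for a regioselective Shapiro reaction.

**Step 8**
Reactants: 14 N′-[(2E)-6-methylhept-5-en-2-ylidene]-2,4,6-tri(propan-2-yl)benzenesulfonohydrazide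
Product: 17 potassium trifluoro(6-methylhepta-1,5-dien-2-yl)borate, via alkenyllithium 15 (not isolated), via lithium trimethoxyborate 16 (not isolated)
Conditions: n-BuLi (2.2 equiv), TMEDA/hexane, −78 °C → 0 °C; B(OMe)3, −78 °C → rt; aq. KHF2
Reagents that add atoms: trimethyl borate, COB(OC)OC; potassium hydrogen difluoride, [K+].F[H-]F
Why: Shapiro reaction deprotonates the methyl group (syn-dianion), giving the less substituted alkenyllithium, which is borylated and converted to the air-stable trifluoroborate.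

**Step 9**
Reactants: 12 methyl (5E,9Z,13E)-2-[bis(2,2,2-trifluoroethoxy)phosphoryl]-6,10-dimethyl-15-oxopentadeca-5,9,13-trienoate; 17 potassium trifluoro(6-methylhepta-1,5-dien-2-yl)borate (1.5 equiv)
Product: 18 methyl (5E,9Z,13R)-2-[bis(2,2,2-trifluoroethoxy)phosphoryl]-6,10-dimethyl-13-(6-methylhepta-1,5-dien-2-yl)-15-oxopentadeca-5,9-dienoate
Conditions: (S)-3,3′-bis(pentafluorophenyl)-1,1′-bi-2-naphthol (20 mol%), 4 Å MS, toluene, 50 °C; aq. NaHCO3
Reagents that add atoms: none
Why: Proposed new method: BINOL-catalysed enantioselective conjugate alkenylboration of an aliphatic enal with an α-branched (1,1-disubstituted) alkenyl trifluoroborate; the sieves take up fluoride so that the diol exchanges onto boron and gives a Lewis-acidic binaphthyl alkenylboronate, the s-cis enal binds boron through its carbonyl oxygen, and the alkenyl group migrates from boron to C-13 through a closed six-membered chair-like transition state, so the boron-bearing carbon is delivered directly (no cation at the CH2 terminus is needed, which is why a 1,1-disubstituted alkenyl that fails as a free π-nucleophile in iminium catalysis should transfer here) and 1,2-addition is geometrically excluded; the 3,3′-aryl groups leave the Re face of C-13 open, which gives 13R, and the boron enolate exchanges with fresh reagent for turnover; the closest known reaction type is the BINOL-catalysed conjugate addition of alkenylboronates and alkenyl trifluoroborates to enones, and new here are the aldehyde acceptor with an aliphatic β-substituent and the α-branched alkenyl donor.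

**Step 10**
Reactants: 18 methyl (5E,9Z,13R)-2-[bis(2,2,2-trifluoroethoxy)phosphoryl]-6,10-dimethyl-13-(6-methylhepta-1,5-dien-2-yl)-15-oxopentadeca-5,9-dienoate
Product: 19 methyl (1Z,4R,7Z,11E)-7,11-dimethyl-4-(6-methylhepta-1,5-dien-2-yl)cyclotetradeca-1,7,11-triene-1-carboxylate
Conditions: KN(SiMe3)2 (1.05 equiv), 18-crown-6 (5 equiv), THF (0.001 M), −78 °C → −40 °C; aq. NH4Cl
Reagents that add atoms: none
Why: Intramolecular Still–Gennari (Horner–Wadsworth–Emmons) olefination under dissociating K/crown conditions gives the kinetic Z-enoate (ester cis to the aldehyde-derived CH2), which here is also the less strained ring-trans alkene of the 14-membered ring; the C4 stereocentre is β to the aldehyde and cannot epimerise.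

**Compound list**
1 | nerylacetone, (5Z)-6,10-dimethylundeca-5,9-dien-2-one | CC(=O)CC/C=C(C)\CCC=C(C)C | starting material
2 | diethyl (5Z)-6,10-dimethylundeca-1,5,9-trien-2-yl phosphate | C=C(OP(=O)(OCC)OCC)CC/C=C(C)\CCC=C(C)C | intermediate
3 | (5Z)-6,10-dimethylundeca-5,9-dien-1-yne | C#CCC/C=C(C)\CCC=C(C)C | intermediate
4 | dimethyl[(1E,5Z)-2,6,10-trimethylundeca-1,5,9-trien-1-yl]alane | C[Al](C)/C=C(\C)CC/C=C(C)\CCC=C(C)C | intermediate
5 | lithium butyl(dimethyl)[(1E,5Z)-2,6,10-trimethylundeca-1,5,9-trien-1-yl]aluminate | [Li+].CCCC[Al-](C)(C)/C=C(\C)CC/C=C(C)\CCC=C(C)C | intermediate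
6 | (3E,7Z)-4,8,12-trimethyltrideca-3,7,11-trien-1-ol | OCC/C=C(\C)CC/C=C(C)\CCC=C(C)C | intermediate
7 | (3E,7Z)-1-iodo-4,8,12-trimethyltrideca-3,7,11-triene | ICC/C=C(\C)CC/C=C(C)\CCC=C(C)C | intermediate
8 | methyl 2-[bis(2,2,2-trifluoroethoxy)phosphoryl]acetate | COC(=O)CP(=O)(OCC(F)(F)F)OCC(F)(F)F | starting material
9 | methyl (5E,9Z)-2-[bis(2,2,2-trifluoroethoxy)phosphoryl]-6,10,14-trimethylpentadeca-5,9,13-trienoate (C-2 racemic) | COC(=O)C(CC/C=C(\C)CC/C=C(C)\CCC=C(C)C)P(=O)(OCC(F)(F)F)OCC(F)(F)F | intermediate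
10 | methyl (5E,9Z,13R)-2-[bis(2,2,2-trifluoroethoxy)phosphoryl]-13,14-dihydroxy-6,10,14-trimethylpentadeca-5,9-dienoate | COC(=O)C(CC/C=C(\C)CC/C=C(C)\CC[C@@H](O)C(C)(C)O)P(=O)(OCC(F)(F)F)OCC(F)(F)F | intermediate
11 | methyl (5E,9Z)-2-[bis(2,2,2-trifluoroethoxy)phosphoryl]-6,10-dimethyl-13-oxotrideca-5,9-dienoate | COC(=O)C(CC/C=C(\C)CC/C=C(C)\CCC=O)P(=O)(OCC(F)(F)F)OCC(F)(F)F | intermediate
12 | methyl (5E,9Z,13E)-2-[bis(2,2,2-trifluoroethoxy)phosphoryl]-6,10-dimethyl-15-oxopentadeca-5,9,13-trienoate | COC(=O)C(CC/C=C(\C)CC/C=C(C)\CC/C=C/C=O)P(=O)(OCC(F)(F)F)OCC(F)(F)F | intermediate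
13 | sulcatone, 6-methylhept-5-en-2-one | CC(=O)CCC=C(C)C | starting material
14 | N′-[(2E)-6-methylhept-5-en-2-ylidene]-2,4,6-tri(propan-2-yl)benzenesulfonohydrazide | C/C(CCC=C(C)C)=N\NS(=O)(=O)c1c(C(C)C)cc(C(C)C)cc1C(C)C | intermediate
15 | (6-methylhepta-1,5-dien-2-yl)lithium | [Li]C(=C)CCC=C(C)C | intermediate
16 | lithium trimethoxy(6-methylhepta-1,5-dien-2-yl)borate | [Li+].CO[B-](OC)(OC)C(=C)CCC=C(C)C | intermediate
17 | potassium trifluoro(6-methylhepta-1,5-dien-2-yl)borate | [K+].F[B-](F)(F)C(=C)CCC=C(C)C | intermediate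
18 | methyl (5E,9Z,13R)-2-[bis(2,2,2-trifluoroethoxy)phosphoryl]-6,10-dimethyl-13-(6-methylhepta-1,5-dien-2-yl)-15-oxopentadeca-5,9-dienoate | C=C(CCC=C(C)C)[C@H](CC/C(C)=C\CC/C(C)=C/CCC(C(=O)OC)P(=O)(OCC(F)(F)F)OCC(F)(F)F)CC=O | intermediate
19 | methyl (1Z,4R,7Z,11E)-7,11-dimethyl-4-(6-methylhepta-1,5-dien-2-yl)cyclotetradeca-1,7,11-triene-1-carboxylate | C=C(CCC=C(C)C)[C@H]1C/C=C(\C(=O)OC)CC/C=C(\C)CC/C=C(/C)CC1 | target

**Totals.** Total step count: 10. Longest linear sequence: 8 steps (steps 1–6, 9, 10); steps 7 and 8 form the two-step branch to the boron reagent.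

**Steps most likely to fail**

Step 9, the proposed new alkenylboration. The aldehyde is a weaker Lewis base than the ketones used so far, it lacks the carbonyl substituent that helps facial control with enones, the α-branched alkenyl group may migrate slowly, and the phosphonate may compete for boron. The fallback uses known chemistry, sets out from enal 12 and comes back at target 19. Nitroethane is added to 12 with (S)-α,α-diphenylprolinol trimethylsilyl ether (10 mol%) and PhCO2H in toluene (Hayashi–Jørgensen iminium catalysis, which delivers the nucleophile to the same Re face) to give the γ-nitro aldehyde F1. K2CO3/18-crown-6 in toluene at high dilution closes the ring by the same Still–Gennari olefination to the macrocyclic nitro ester F2. NaOMe followed by buffered aqueous TiCl3 (McMurry variant of the Nef reaction) gives the macrocyclic methyl ketone F3. KN(SiMe3)2 and PhNTf2 at −78 °C give the kinetic enol triflate F4, and Negishi coupling of F4 with (4-methylpent-3-en-1-yl)zinc bromide and Pd(PPh3)4 gives 19.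

Step 10, the macrocyclic Still–Gennari closure. Oligomerisation or an eroded Z/E ratio in the ring-forming olefination are the risks. The fallback changes the olefination reagent class and therefore the substrate; it sets out from iodide 7 and comes back at 19. Methyl 2-(diphenoxyphosphoryl)acetate is alkylated with 7 (NaH, DMF) to give the diaryl phosphonate F5. The conditions of steps 5, 6 and 9 then give in turn the terminal diol F6 (not isolated), the aldehyde F7, the enal F8 and the chiral aldehyde F9. F9 is added by syringe pump to NaI and DBU in THF at 0 °C (Ando olefination under amine-base conditions, Z-selective through the aryloxy phosphonate and compatible with slow addition), which gives 19.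

Step 5, the site-selective dihydroxylation and cleavage. Osmylation may not discriminate well enough between the terminal and the two internal trisubstituted alkenes. The fallback sets out from 9 and comes back at 11 and relies on van Tamelen's terminal-selective halohydrin formation in aqueous medium. NBS in THF/H2O at 0 °C gives the terminal bromohydrin F10, DBU in CH2Cl2 closes it to the terminal epoxide F11, and H5IO6 in THF/H2O cleaves F11 to 11.

**Further compounds**
F1 | step 9 | methyl (5E,9Z,13R)-2-[bis(2,2,2-trifluoroethoxy)phosphoryl]-6,10-dimethyl-13-(1-nitroethyl)-15-oxopentadeca-5,9-dienoate | CC([N+](=O)[O-])[C@H](CC/C(C)=C\CC/C(C)=C/CCC(C(=O)OC)P(=O)(OCC(F)(F)F)OCC(F)(F)F)CC=O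
F2 | step 9 | methyl (1Z,4R,7Z,11E)-7,11-dimethyl-4-(1-nitroethyl)cyclotetradeca-1,7,11-triene-1-carboxylate | CC([N+](=O)[O-])[C@H]1C/C=C(\C(=O)OC)CC/C=C(\C)CC/C=C(/C)CC1
F3 | step 9 | methyl (1Z,4R,7Z,11E)-4-acetyl-7,11-dimethylcyclotetradeca-1,7,11-triene-1-carboxylate | CC(=O)[C@H]1C/C=C(\C(=O)OC)CC/C=C(\C)CC/C=C(/C)CC1
F4 | step 9 | methyl (1Z,4R,7Z,11E)-7,11-dimethyl-4-[1-(trifluoromethylsulfonyloxy)ethenyl]cyclotetradeca-1,7,11-triene-1-carboxylate | C=C(OS(=O)(=O)C(F)(F)F)[C@H]1C/C=C(\C(=O)OC)CC/C=C(\C)CC/C=C(/C)CC1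
F5 | step 10 | methyl (5E,9Z)-2-(diphenoxyphosphoryl)-6,10,14-trimethylpentadeca-5,9,13-trienoate | COC(=O)C(CC/C=C(\C)CC/C=C(C)\CCC=C(C)C)P(=O)(Oc1ccccc1)Oc1ccccc1
F6 | step 10 | methyl (5E,9Z,13R)-2-(diphenoxyphosphoryl)-13,14-dihydroxy-6,10,14-trimethylpentadeca-5,9-dienoate | COC(=O)C(CC/C=C(\C)CC/C=C(C)\CC[C@@H](O)C(C)(C)O)P(=O)(Oc1ccccc1)Oc1ccccc1
F7 | step 10 | methyl (5E,9Z)-2-(diphenoxyphosphoryl)-6,10-dimethyl-13-oxotrideca-5,9-dienoate | COC(=O)C(CC/C=C(\C)CC/C=C(C)\CCC=O)P(=O)(Oc1ccccc1)Oc1ccccc1
F8 | step 10 | methyl (5E,9Z,13E)-2-(diphenoxyphosphoryl)-6,10-dimethyl-15-oxopentadeca-5,9,13-trienoate | COC(=O)C(CC/C=C(\C)CC/C=C(C)\CC/C=C/C=O)P(=O)(Oc1ccccc1)Oc1ccccc1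
F9 | step 10 | methyl (5E,9Z,13R)-2-(diphenoxyphosphoryl)-6,10-dimethyl-13-(6-methylhepta-1,5-dien-2-yl)-15-oxopentadeca-5,9-dienoate | C=C(CCC=C(C)C)[C@H](CC/C(C)=C\CC/C(C)=C/CCC(C(=O)OC)P(=O)(Oc1ccccc1)Oc1ccccc1)CC=O
F10 | step 5 | methyl (5E,9Z)-2-[bis(2,2,2-trifluoroethoxy)phosphoryl]-13-bromo-14-hydroxy-6,10,14-trimethylpentadeca-5,9-dienoate (racemic at C-13) | COC(=O)C(CC/C=C(\C)CC/C=C(C)\CCC(Br)C(C)(C)O)P(=O)(OCC(F)(F)F)OCC(F)(F)F
F11 | step 5 | methyl (5E,9Z)-2-[bis(2,2,2-trifluoroethoxy)phosphoryl]-12-(3,3-dimethyloxiran-2-yl)-6,10-dimethyldodeca-5,9-dienoate | COC(=O)C(CC/C=C(\C)CC/C=C(C)\CCC1OC1(C)C)P(=O)(OCC(F)(F)F)OCC(F)(F)F
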